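**Strategy.** Everything rests on cutting C4–C4a of ring C, which turns the flavan into an aryl 1-arylpropargyl ether. Ring A is a 2-substituted 5-methoxyresorcinol in which O1 and O7 flank C8 and stay equivalent while C8 carries bromine, so one Mitsunobu etherification both desymmetrises it and sets C2. A monovalent-gold-catalysed hydroarylation then closes ring C in one operation at the only free carbon ortho to O1, leaving C2 intact and delivering the C3=C4 alkene whose syn-dihydroxylation anti to ring B gives the 3,4-cis-diol. The precursor is the (S)-propargyl ether bearing bromine at C8 and pivalates on O7 and O4'.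

Key step: step 9

Assumption: (R,R)-ProPhenol is taken to direct the alkynylzinc to the Re face of the aldehyde, as in its reported alkynylations; should the first run show the opposite sense, (S,S)-ProPhenol is used and nothing else changes.

Step 1
Reactants: 1 5-methoxybenzene-1,3-diol
Product: 2 1-methoxy-3,5-bis(methoxymethoxy)benzene
Conditions: MOMCl (2.5 equiv), iPr2NEt, CH2Cl2, 0 °C to rt
Reagents that add atoms: chloromethyl methyl ether, COCCl
Why: Williamson-type O-alkylation of both phenols gives two MOM ethers, which are strong, chelating and acid-removable directing groups for the metalation that follows.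

Step 2
Reactants: 2 1-methoxy-3,5-bis(methoxymethoxy)benzene
Product: 4 2-bromo-5-methoxy-1,3-bis(methoxymethoxy)benzene, via [4-methoxy-2,6-bis(methoxymethoxy)phenyl]lithium 3 (not isolated)
Conditions: n-BuLi, THF, 0 °C; then BrCl2C–CCl2Br, −78 °C to rt
Reagents that add atoms: 1,2-dibromo-1,1,2,2-tetrachloroethane, BrC(Cl)(Cl)C(Cl)(Cl)Br
Why: Directed ortho-metalation should remove the proton flanked by the two chelating MOM ethers in preference to those beside the weaker methoxy director, and the aryllithium is then brominated by halogen transfer from the polyhaloethane.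

Step 3
Reactants: 4 2-bromo-5-methoxy-1,3-bis(methoxymethoxy)benzene
Product: 5 2-bromo-5-methoxybenzene-1,3-diol
Conditions: HCl (aq., cat.), MeOH, 40 °C
Reagents that add atoms: none
Why: Acid-catalysed acetal exchange with methanol (MOM cleavage) frees both phenols and restores the mirror symmetry that makes the two oxygens equivalent, the aryl bromide being inert to dilute acid.

Step 4
Reactants: 6 4-hydroxybenzaldehyde
Product: 7 4-formylphenyl pivalate
Conditions: PivCl, Et3N, DMAP (cat.), CH2Cl2, 0 °C to rt
Reagents that add atoms: pivaloyl chloride, CC(C)(C)C(Cl)=O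
Why: DMAP-catalysed O-acylation gives a hindered aryl ester that should survive the organozinc, Mitsunobu, gold, osmium and palladium steps and that makes ring B less able to stabilise a benzylic cation.

Step 5
Reactants: 7 4-formylphenyl pivalate; 8 ethynyltrimethylsilane
Product: 10 (S)-4-[1-hydroxy-3-(trimethylsilyl)prop-2-yn-1-yl]phenyl pivalate, via methyl[(trimethylsilyl)ethynyl]zinc 9 (not isolated)
Conditions: (R,R)-ProPhenol (10 mol %), Ph3PO (20 mol %), Me2Zn (3 equiv), toluene, 0–4 °C; aq. NH4Cl
Reagents that add atoms: none
Why: Catalytic enantioselective alkynylation of an aldehyde by a zinc acetylide in the chiral dinuclear zinc pocket should deliver the alkyne to the Re face and set the carbinol centre as S, Me2Zn itself neither adding to the aldehyde nor attacking the pivalate; this direct addition is preferred to reducing the corresponding ynone, where aryl and alkynyl groups would compete for the same site of a transfer-hydrogenation catalyst.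

Step 6
Reactants: 10 (S)-4-[1-hydroxy-3-(trimethylsilyl)prop-2-yn-1-yl]phenyl pivalate
Product: 11 (R)-4-(1-hydroxyprop-2-yn-1-yl)phenyl pivalate
Conditions: TBAF, AcOH (1:1), THF, 0 °C
Reagents that add atoms: none
Why: Fluoride-induced protodesilylation of the alkynylsilane under acetic acid buffering should spare the aryl pivalate that carbonate in methanol would cleave; the descriptor changes from S to R only because the bare ethynyl group ranks below the aryl group, and a recrystallisation here would raise the enantiomeric purity if needed.

Step 7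
Reactants: 5 2-bromo-5-methoxybenzene-1,3-diol; 11 (R)-4-(1-hydroxyprop-2-yn-1-yl)phenyl pivalate
Product: 12 (S)-4-[1-(2-bromo-3-hydroxy-5-methoxyphenoxy)prop-2-yn-1-yl]phenyl pivalate
Conditions: PPh3, DIAD, toluene, 0 °C to rt; 5 in threefold excess
Reagents that add atoms: none
Why: Mitsunobu etherification, in which the acidic ortho-bromophenol displaces the alkoxyphosphonium by SN2 with inversion (R alcohol to S ether), the excess of the symmetric diol suppressing double etherification and the electron-poor ring B disfavouring ionisation.

Step 8
Reactants: 12 (S)-4-[1-(2-bromo-3-hydroxy-5-methoxyphenoxy)prop-2-yn-1-yl]phenyl pivalate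
Product: 13 (S)-2-bromo-5-methoxy-3-{1-[4-(pivaloyloxy)phenyl]prop-2-yn-1-yloxy}phenyl pivalate
Conditions: PivCl, Et3N, DMAP (cat.), CH2Cl2, 0 °C
Reagents that add atoms: pivaloyl chloride, CC(C)(C)C(Cl)=O
Why: O-acylation of the remaining phenol removes the acidic proton and gives both phenols the same base-labile protecting group, so that one operation can free them at the end.

Step 9
Reactants: 13 (S)-2-bromo-5-methoxy-3-{1-[4-(pivaloyloxy)phenyl]prop-2-yn-1-yloxy}phenyl pivalate
Product: 14 (2S)-8-bromo-5-methoxy-7,4'-bis(pivaloyloxy)flav-3-ene
Conditions: Ph3PAuNTf2 (3 mol %), CH2Cl2, 0 °C to rt, dark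
Reagents that add atoms: none
Why: The cationic monovalent gold complex binds the terminal alkyne as a π-acid, the arene carbon lying between the ether oxygen and the methoxy group attacks the terminal alkyne carbon to give a vinylgold arenium ion, and proton loss followed by protodeauration releases the 2H-chromene and the catalyst. The closest known reaction type is the gold- or platinum-catalysed intramolecular hydroarylation (Friedel–Crafts-type alkenylation) of aryl propargyl ethers to 2H-chromenes. Ring C closes in the 6-endo-dig mode by forming C4–C4a. No new stereocentre arises, and C2 should be carried through unchanged because none of its bonds is broken. The step needs 6-endo rather than 5-exo closure, a single arene regiochemistry and no ionisation at C2: the unsubstituted alkyne terminus and the electron-rich free ortho carbon favour 6-endo attack, the C8 bromine blocks the other ortho site, and the pivaloyloxy group on ring B makes the benzylic propargylic cation unfavourable. A low catalyst loading, a non-coordinating solvent and exclusion of light and acid should keep the flavene from electrocyclic ring opening or oxidation.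

Step 10
Reactants: 14 (2S)-8-bromo-5-methoxy-7,4'-bis(pivaloyloxy)flav-3-ene
Product: 15 (2R,3S,4S)-8-bromo-3,4-dihydroxy-5-methoxy-2-[4-(pivaloyloxy)phenyl]chroman-7-yl pivalate
Conditions: K2OsO4·2H2O (2 mol %), NMO, acetone/H2O, 0 °C to rt
Reagents that add atoms: N-methylmorpholine N-oxide, C[N+]1([O-])CCOCC1; water, O
Why: Osmium-catalysed syn-dihydroxylation (concerted [3+2] addition of octavalent osmium tetroxide regenerated by NMO) should occur on the face of C3=C4 opposite the C2 aryl group, setting C3 and C4 together as the 2,3-trans-3,4-cis diol; C2 is untouched and is named R only because C3 now outranks the aryl carbon.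

Step 11
Reactants: 15 (2R,3S,4S)-8-bromo-3,4-dihydroxy-5-methoxy-2-[4-(pivaloyloxy)phenyl]chroman-7-yl pivalate; 16 tributyl(3-methylbut-2-en-1-yl)stannane
Product: 17 (2R,3S,4S)-3,4-dihydroxy-5-methoxy-8-(3-methylbut-2-en-1-yl)-2-[4-(pivaloyloxy)phenyl]chroman-7-yl pivalate
Conditions: Pd(PPh3)4 (10 mol %), DMF, 90 °C, degassed
Reagents that add atoms: none
Why: Stille cross-coupling, in which zerovalent palladium inserts into the C8–Br bond, the prenyl group is transferred from tin and reductive elimination at the less hindered primary allyl terminus should give the linear prenyl arene; the neutral conditions tolerate the free diol and both esters, and the prenyl alkene enters only after the oxidation it would not survive.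

Step 12
Reactants: 17 (2R,3S,4S)-3,4-dihydroxy-5-methoxy-8-(3-methylbut-2-en-1-yl)-2-[4-(pivaloyloxy)phenyl]chroman-7-yl pivalate
Product: 18 5-O-methyl-8-prenylafzelechin-4β-ol, (2R,3S,4S)-2-(4-hydroxyphenyl)-5-methoxy-8-(3-methylbut-2-en-1-yl)chroman-3,4,7-triol
Conditions: K2CO3 (0.5 equiv), MeOH, 0 °C to rt, argon; pH 7 buffer
Reagents that add atoms: none
Why: Base-catalysed transesterification (methanolysis) should cleave both aryl pivalates, which as phenol esters react far faster than alkyl esters, while substoichiometric carbonate, low temperature and a buffered quench keep phenoxide-driven loss of the C4 hydroxyl slow and leave all three stereocentres untouched.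

**Compound list**

1 | 5-methoxybenzene-1,3-diol | COc1cc(O)cc(O)c1 | starting material
2 | 1-methoxy-3,5-bis(methoxymethoxy)benzene | COCOc1cc(OC)cc(OCOC)c1 | intermediate
3 | [4-methoxy-2,6-bis(methoxymethoxy)phenyl]lithium | [Li]c1c(OCOC)cc(OC)cc1OCOC | intermediate
4 | 2-bromo-5-methoxy-1,3-bis(methoxymethoxy)benzene | COCOc1cc(OC)cc(OCOC)c1Br | intermediate
5 | 2-bromo-5-methoxybenzene-1,3-diol | COc1cc(O)c(Br)c(O)c1 | intermediate
6 | 4-hydroxybenzaldehyde | O=Cc1ccc(O)cc1 | starting material
7 | 4-formylphenyl pivalate | O=Cc1ccc(OC(=O)C(C)(C)C)cc1 | intermediate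
8 | ethynyltrimethylsilane | C#C[Si](C)(C)C | starting material
9 | methyl[(trimethylsilyl)ethynyl]zinc | C[Zn]C#C[Si](C)(C)C | intermediate
10 | (S)-4-[1-hydroxy-3-(trimethylsilyl)prop-2-yn-1-yl]phenyl pivalate | C[Si](C)(C)C#C[C@@H](O)c1ccc(OC(=O)C(C)(C)C)cc1 | intermediate
11 | (R)-4-(1-hydroxyprop-2-yn-1-yl)phenyl pivalate | C#C[C@@H](O)c1ccc(OC(=O)C(C)(C)C)cc1 | intermediate
12 | (S)-4-[1-(2-bromo-3-hydroxy-5-methoxyphenoxy)prop-2-yn-1-yl]phenyl pivalate | COc1cc(O)c(Br)c(O[C@@H](C#C)c2ccc(OC(=O)C(C)(C)C)cc2)c1 | intermediate
13 | (S)-2-bromo-5-methoxy-3-{1-[4-(pivaloyloxy)phenyl]prop-2-yn-1-yloxy}phenyl pivalate | COc1cc(OC(=O)C(C)(C)C)c(Br)c(O[C@@H](C#C)c2ccc(OC(=O)C(C)(C)C)cc2)c1 | intermediate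
14 | (2S)-8-bromo-5-methoxy-7,4'-bis(pivaloyloxy)flav-3-ene | COc1cc(OC(=O)C(C)(C)C)c(Br)c2c1C=C[C@@H](c1ccc(OC(=O)C(C)(C)C)cc1)O2 | intermediate
15 | (2R,3S,4S)-8-bromo-3,4-dihydroxy-5-methoxy-2-[4-(pivaloyloxy)phenyl]chroman-7-yl pivalate | COc1cc(OC(=O)C(C)(C)C)c(Br)c2c1[C@H](O)[C@H](O)[C@@H](c1ccc(OC(=O)C(C)(C)C)cc1)O2 | intermediate
16 | tributyl(3-methylbut-2-en-1-yl)stannane | CCCC[Sn](CCCC)(CCCC)CC=C(C)C | starting material
17 | (2R,3S,4S)-3,4-dihydroxy-5-methoxy-8-(3-methylbut-2-en-1-yl)-2-[4-(pivaloyloxy)phenyl]chroman-7-yl pivalate | COc1cc(OC(=O)C(C)(C)C)c(CC=C(C)C)c2c1[C@H](O)[C@H](O)[C@@H](c1ccc(OC(=O)C(C)(C)C)cc1)O2 | intermediate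
18 | 5-O-methyl-8-prenylafzelechin-4β-ol | COc1cc(O)c(CC=C(C)C)c2c1[C@H](O)[C@H](O)[C@@H](c1ccc(O)cc1)O2 | target

**Step count and risks**

Total steps: 12. Longest linear sequence: 9 steps (steps 1–3 then 7–12 from 5-methoxybenzene-1,3-diol, or equally steps 4–6 then 7–12 from 4-hydroxybenzaldehyde).

Step 7 (Mitsunobu etherification). The coupling may stall at the ortho-brominated phenol, a second etherification of the symmetric diol or SN2′ attack at the alkyne terminus may intrude, and partial ionisation of the alkoxyphosphonium may erode the configuration at C2. The fallback sets out from 11 and 5. Acetylation of 11 (Ac2O, pyridine, DMAP) would give (R)-1-[4-(pivaloyloxy)phenyl]prop-2-yn-1-yl acetate F1. Copper-catalysed enantioselective propargylic etherification of diol 5 with F1 (CuOTf·0.5C6H6, chiral pybox ligand, iPr2NEt, low temperature) should then come back to the route at 12. This substitution runs through a monovalent copper allenylidene, which erases the configuration of F1, so C2 would be set by the ligand (the antipode giving the S ether is chosen) and not by an SN2 event at a hindered phenol.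

Step 11 (Stille prenylation). Oxidative addition into the doubly ortho-oxygenated C8–Br bond may be slow, the hindered prenylstannane may transmetalate sluggishly or couple through its tertiary terminus, and prolonged heating may lead to hydrodebromination or stress the benzylic diol. The fallback sets out from 15. Stille coupling with the unhindered allyltributylstannane under the same zerovalent palladium catalysis would give (2R,3S,4S)-8-allyl-3,4-dihydroxy-5-methoxy-2-[4-(pivaloyloxy)phenyl]chroman-7-yl pivalate F2, for which no regiochemical ambiguity exists. Cross-metathesis of F2 with 2-methylbut-2-ene (second-generation Grubbs catalyst, CH2Cl2, 40 °C) should turn the allyl into the prenyl group and come back at 17.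

Step 5 (asymmetric alkynylation). Facial discrimination may fall short for a para-acyloxybenzaldehyde or run in the sense opposite to that assumed, and any shortfall would be carried into C2 of every later compound. The fallback sets out from 7 and 8. Deprotonation of 8 with n-BuLi would give lithium (trimethylsilyl)acetylide F3, whose addition to 7 at −78 °C should give racemic 4-[1-hydroxy-3-(trimethylsilyl)prop-2-yn-1-yl]phenyl pivalate F4. Oxidation with MnO2 would give 4-[3-(trimethylsilyl)prop-2-ynoyl]phenyl pivalate F5. Midland reduction of F5 with B-isopinocampheyl-9-borabicyclo[3.3.1]nonane made from (−)-α-pinene, in which the slim alkyne takes the small-group position and the aryl ring the large one, should come back at 10.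

**Further compounds**

F1 | step 7 | (R)-1-[4-(pivaloyloxy)phenyl]prop-2-yn-1-yl acetate | C#C[C@@H](OC(C)=O)c1ccc(OC(=O)C(C)(C)C)cc1
F2 | step 11 | (2R,3S,4S)-8-allyl-3,4-dihydroxy-5-methoxy-2-[4-(pivaloyloxy)phenyl]chroman-7-yl pivalate | COc1cc(OC(=O)C(C)(C)C)c(CC=C)c2c1[C@H](O)[C@H](O)[C@@H](c1ccc(OC(=O)C(C)(C)C)cc1)O2
F3 | step 5 | lithium (trimethylsilyl)acetylide | [Li]C#C[Si](C)(C)C
F4 | step 5 | racemic 4-[1-hydroxy-3-(trimethylsilyl)prop-2-yn-1-yl]phenyl pivalate | C[Si](C)(C)C#CC(O)c1ccc(OC(=O)C(C)(C)C)cc1
F5 | step 5 | 4-[3-(trimethylsilyl)prop-2-ynoyl]phenyl pivalate | C[Si](C)(C)C#CC(=O)c1ccc(OC(=O)C(C)(C)C)cc1
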